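**Retrosynthetic overview**
- The target is taken back through its two aryl methyl ethers and a lost carboxyl group to 2,4-dihydroxy-6-(10-phenyldecyl)benzoic acid.
- The strategy rests on ring A, the benzene ring with oxygen on two meta carbons and the 10-phenyldecyl chain on the carbon meta to both. Its six carbons are read as C2–C7 of a linear 3,5,7-triketo acid, with the ring oxygens on C3 and C5 and the chain on C7.
- Ring A is opened at the C2–C7 bond (aldol disconnection). It is the only ring the route forms; the terminal phenyl ring is bought.
- The triketo acid comes from CO2 and 16-phenylhexadecane-2,4,6-trione, and the triketone from acetylacetone and methyl 11-phenylundecanoate.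
- The ester comes from 11-bromoundecanoic acid and phenylmagnesium bromide by a copper-catalysed coupling.

Key step: step 5

Remark: the target has no stereocentre, so no stereocontrol is needed; LiN(iPr)2 is taken as a commercial solution.

**Step 1**
Reactants: 1 11-bromoundecanoic acid; 2 phenylmagnesium bromide
Product: 4 11-phenylundecanoic acid, via bromomagnesium 11-bromoundecanoate 3 (not isolated)
Conditions: PhMgBr (2.3 equiv), Li2CuCl4 (3 mol %), THF, −20 °C to rt; then aq. HCl
Reagents that add atoms: none
Why: Copper-catalysed Kochi-type cross-coupling of an aryl Grignard reagent with a primary alkyl bromide; the first equivalent of 2 turns the acid into its magnesium carboxylate 3, which the Grignard reagent does not attack, so only the C–Br bond should react.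

**Step 2**
Reactants: 4 11-phenylundecanoic acid
Product: 5 methyl 11-phenylundecanoate
Conditions: MeOH, H2SO4 (cat.), reflux
Reagents that add atoms: methanol, CO
Why: Fischer esterification of an unhindered aliphatic acid, driven by methanol as solvent.

**Step 3**
Reactants: 5 methyl 11-phenylundecanoate; 6 acetylacetone (pentane-2,4-dione)
Product: 8 16-phenylhexadecane-2,4,6-trione, via dilithium penta-1,3-diene-2,4-diolate 7 (not isolated)
Conditions: 6 (2.5 equiv), LiN(iPr)2 (5 equiv), THF, 0 °C; then 5, 0 °C to rt; cold 1 M HCl
Reagents that add atoms: none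
Why: Claisen-type acylation of a 1,3-diketone dianion at its terminal carbon, the most nucleophilic site; the excess dianion takes up the proton of the more acidic triketone product so that the acylation can go to completion.

**Step 4**
Reactants: 8 16-phenylhexadecane-2,4,6-trione; 9 carbon dioxide
Product: 11 3,5,7-trioxo-17-phenylheptadecanoic acid, via trilithium 16-phenylhexadeca-1,3,5-triene-2,4,6-triolate 10 (not isolated)
Conditions: LiN(iPr)2 (3.5 equiv), THF, 0 °C; CO2 (g), −78 to −20 °C; cold 1 M HCl/Et2O, 0 °C, used at once
Reagents that add atoms: none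
Why: Terminal carboxylation of a 1,3,5-triketone trianion: after the two doubly activated methylene groups, the third deprotonation should take place kinetically at the unhindered C1 methyl group rather than at the C7 methylene, and this most basic carbanion captures CO2; cold work-up keeps the β-keto acid from losing CO2.

**Step 5**
Reactants: 11 3,5,7-trioxo-17-phenylheptadecanoic acid
Product: 13 2,4-dihydroxy-6-(10-phenyldecyl)benzoic acid, via 2-hydroxy-4,6-dioxo-2-(10-phenyldecyl)cyclohexane-1-carboxylic acid 12 (not isolated)
Conditions: 1 M aq. KOH (degassed), Ar, 0 °C to rt; then 2 M HCl, 0 °C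
Reagents that add atoms: none
Why: In aqueous KOH compound 11 is a carboxylate enolate, and C2, activated by the carboxylate and the C3 carbonyl, adds to the C7 ketone in an intramolecular aldol addition that forms the C2–C7 bond and gives the cyclic β-hydroxy ketone 12. The closure is a 6-(enolendo)-exo-trig ring formation, and it becomes irreversible when 12 loses water by E1cB elimination and the C3 and C5 carbonyl groups tautomerize to the two phenols of ring A. The closest known reaction type is the base-mediated aldol aromatization of 3,5,7-triketo acids to β-resorcylic acids of the orsellinic acid type. No stereocentre remains in 13, so the configuration of the two transient stereocentres of 12 does not matter. The step needs the aldol mode to win over the Claisen mode (C6 onto C1), over lactonization to a 4-hydroxy-2-pyrone and over decarboxylation; C1 as a carboxylate anion is neither an acyl acceptor nor able to lactonize in base, and the salt of the β-keto acid should not lose CO2 in the cold. Because the C7 carbonyl already carries the 10-phenyldecyl chain, the chain ends up on C6 of the resorcylic acid without any aryl–alkyl bond formation.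

**Step 6**
Reactants: 13 2,4-dihydroxy-6-(10-phenyldecyl)benzoic acid
Product: 14 5-(10-phenyldecyl)benzene-1,3-diol
Conditions: DMF, 150 °C, Ar
Reagents that add atoms: none
Why: Thermal protodecarboxylation of a β-resorcylic acid; ipso-protonation ortho and para to the hydroxyl groups gives a cyclohexadienone that behaves as a β-keto acid and loses CO2.

**Step 7**
Reactants: 14 5-(10-phenyldecyl)benzene-1,3-diol
Product: 15 1,3-dimethoxy-5-(10-phenyldecyl)benzene (target)
Conditions: Me2SO4 (2.5 equiv), K2CO3, acetone, reflux; then aq. NH3
Reagents that add atoms: dimethyl sulfate, COS(=O)(=O)OC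
Why: Williamson-type double O-methylation of the two phenoxides; no other nucleophilic site is present.

**Compound list**
1 | 11-bromoundecanoic acid | OC(=O)CCCCCCCCCCBr | starting material
2 | phenylmagnesium bromide | Br[Mg]c1ccccc1 | starting material
3 | bromomagnesium 11-bromoundecanoate | [O-]C(=O)CCCCCCCCCCBr.[Mg+2].[Br-] | intermediate
4 | 11-phenylundecanoic acid | OC(=O)CCCCCCCCCCc1ccccc1 | intermediate
5 | methyl 11-phenylundecanoate | COC(=O)CCCCCCCCCCc1ccccc1 | intermediate
6 | acetylacetone (pentane-2,4-dione) | CC(=O)CC(C)=O | starting material
7 | dilithium penta-1,3-diene-2,4-diolate (acetylacetone dianion) | [Li+].[Li+].C=C([O-])C=C(C)[O-] | intermediate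
8 | 16-phenylhexadecane-2,4,6-trione | CC(=O)CC(=O)CC(=O)CCCCCCCCCCc1ccccc1 | intermediate
9 | carbon dioxide | O=C=O | starting material
10 | trilithium 16-phenylhexadeca-1,3,5-triene-2,4,6-triolate | [Li+].[Li+].[Li+].C=C([O-])C=C([O-])C=C([O-])CCCCCCCCCCc1ccccc1 | intermediate
11 | 3,5,7-trioxo-17-phenylheptadecanoic acid | OC(=O)CC(=O)CC(=O)CC(=O)CCCCCCCCCCc1ccccc1 | intermediate
12 | 2-hydroxy-4,6-dioxo-2-(10-phenyldecyl)cyclohexane-1-carboxylic acid (mixture of stereoisomers) | OC(=O)C1C(=O)CC(=O)CC1(O)CCCCCCCCCCc1ccccc1 | intermediate
13 | 2,4-dihydroxy-6-(10-phenyldecyl)benzoic acid | OC(=O)c1c(O)cc(O)cc1CCCCCCCCCCc1ccccc1 | intermediate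
14 | 5-(10-phenyldecyl)benzene-1,3-diol | Oc1cc(O)cc(CCCCCCCCCCc2ccccc2)c1 | intermediate
15 | 1,3-dimethoxy-5-(10-phenyldecyl)benzene | COc1cc(CCCCCCCCCCc2ccccc2)cc(OC)c1 | target

**Totals**
Total step count: 7. Longest linear sequence: 7 steps (1 to 15).

**Steps most likely to fail**

1. Step 4. The third deprotonation may be incomplete or may occur at the C7 methylene instead of the C1 methyl group, and the β-keto acid may lose CO2 during acidic work-up. The fallback avoids the trianion and brings in the carboxyl carbon in masked form. It sets out from 5 and comes back at 13.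
   - Ester 5 is converted with MeNH(OMe)·HCl and iPrMgCl in THF at −20 °C into N-methoxy-N-methyl-11-phenylundecanamide F1.
   - Commercial 2,2,6-trimethyl-4H-1,3-dioxin-4-one is enolized with LiN(SiMe3)2 and acetylated with acetyl chloride to give 2,2-dimethyl-6-(2-oxopropyl)-4H-1,3-dioxin-4-one F2.
   - F2 is deprotonated twice with LiN(iPr)2 in THF at −78 °C and acylated at its terminal methyl carbon by F1, giving 6-(2,4-dioxo-14-phenyltetradecyl)-2,2-dimethyl-4H-1,3-dioxin-4-one F3.
   - Et3N in CH2Cl2 at rt should then bring about the same C2–C7 aldol aromatization, giving 7-hydroxy-2,2-dimethyl-5-(10-phenyldecyl)-4H-1,3-benzodioxin-4-one F4.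
   - Saponification of F4 with KOH in aqueous MeOH and cold acidification gives 13.

2. Step 5. The acid may decarboxylate before the ring closes, hydroxide may cleave the polyketone chain by retro-Claisen reaction, and lactonization to a pyrone may occur on acidification. The fallback runs the same ring closure on the ester, which cannot decarboxylate, under non-hydroxide conditions. It sets out from 11 and comes back at 14.
   - Acid 11 is esterified with Me3SiCHN2 in toluene/MeOH at 0 °C to methyl 3,5,7-trioxo-17-phenylheptadecanoate F5.
   - F5 is cyclized with Cs2CO3 in MeOH and aromatized with HCl in MeOH to methyl 2,4-dihydroxy-6-(10-phenyldecyl)benzoate F6.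
   - Refluxing aqueous NaOH followed by acidification saponifies and decarboxylates F6 to 14.

3. Step 3. The dianion may be quenched by proton transfer from the enolizable ester or from the product, and the ester may self-condense, so that conversion stalls. The fallback makes the same C–C bond at the aldehyde oxidation level. It sets out from 5 and comes back at 8.
   - Ester 5 is reduced with iBu2AlH in CH2Cl2 at −78 °C to 11-phenylundecanal F7.
   - Aldol addition of dianion 7 (THF, −78 to 0 °C) gives racemic 6-hydroxy-16-phenylhexadecane-2,4-dione F8.
   - Oxidation of F8 with Dess–Martin periodinane and NaHCO3 in CH2Cl2 at 0 °C gives 8.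

**Further compounds**
F1 | step 4 | N-methoxy-N-methyl-11-phenylundecanamide | CON(C)C(=O)CCCCCCCCCCc1ccccc1
F2 | step 4 | 2,2-dimethyl-6-(2-oxopropyl)-4H-1,3-dioxin-4-one | CC(=O)CC1=CC(=O)OC(C)(C)O1
F3 | step 4 | 6-(2,4-dioxo-14-phenyltetradecyl)-2,2-dimethyl-4H-1,3-dioxin-4-one | CC1(C)OC(=O)C=C(CC(=O)CC(=O)CCCCCCCCCCc2ccccc2)O1
F4 | step 4 | 7-hydroxy-2,2-dimethyl-5-(10-phenyldecyl)-4H-1,3-benzodioxin-4-one | CC1(C)OC(=O)c2c(CCCCCCCCCCc3ccccc3)cc(O)cc2O1
F5 | step 5 | methyl 3,5,7-trioxo-17-phenylheptadecanoate | COC(=O)CC(=O)CC(=O)CC(=O)CCCCCCCCCCc1ccccc1
F6 | step 5 | methyl 2,4-dihydroxy-6-(10-phenyldecyl)benzoate | COC(=O)c1c(O)cc(O)cc1CCCCCCCCCCc1ccccc1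
F7 | step 3 | 11-phenylundecanal | O=CCCCCCCCCCCc1ccccc1
F8 | step 3 | 6-hydroxy-16-phenylhexadecane-2,4-dione (racemic) | CC(=O)CC(=O)CC(O)CCCCCCCCCCc1ccccc1
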